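The route hinges on breaking the C4–C5 bond of the dihydropyran (ring atoms O1, C2–C6). Because the ester-bearing C5 is flanked by C4 and by C6, which is bonded to the ring oxygen, the C5–C6 unit can be delivered as a methyl malonate acylating the oxygen on C2, C6 arriving as a lactone carbonyl. A single base-mediated conjugate addition of the malonate carbon onto a tethered E-enoate then makes C4–C5, closes the six-membered ring and fixes C4 trans to C3. The cyclisation substrate is an acyclic (4S,5S)-hexenoate whose two stereocentres come from an Evans crotonyl aldol and which already carries the hydroxytyrosol ester as its dibenzyl ether.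

Key step: step 9

Remark: ring atoms are numbered O1, C2 (CH3), C3 (CHO), C4 (CH2CO2R), C5 (CO2Me), C6 (=CH–O). On this numbering the target is (2S,3R,4R) with methyl, formyl and acetate arm mutually trans, which requires the R auxiliary and a (4S,5S) cyclisation substrate. The catechol is carried as its dibenzyl ether so that the last step is a neutral hydrogenolysis and not an aqueous acid treatment of the β-alkoxy aldehyde.

Step 1
Reactants: 1 (R)-4-benzyl-1,3-oxazolidin-2-one; 2 (E)-but-2-enoyl chloride
Product: 4 (4R)-4-benzyl-3-[(2E)-but-2-enoyl]-1,3-oxazolidin-2-one, via N-lithio oxazolidinone 3 (not isolated)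
Conditions: n-BuLi, THF, −78 °C; then 2, −78 to 0 °C
Reagents that add atoms: none
Why: N-acylation of the lithiated oxazolidinone by the acid chloride (standard Evans imide formation) should be fast at low temperature, where conjugate addition to the crotonyl unit does not compete; no stereocentre is formed.

Step 2
Reactants: 4 (4R)-4-benzyl-3-[(2E)-but-2-enoyl]-1,3-oxazolidin-2-one; 5 acetaldehyde
Product: 8 (4R)-4-benzyl-3-[(2R,3S)-2-ethenyl-3-hydroxybutanoyl]-1,3-oxazolidin-2-one, via Z-boron dienolate 6 (not isolated), via boron aldolate 7 (not isolated)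
Conditions: Bu2BOTf, Et3N, CH2Cl2, −78 to 0 °C; 5, −78 to 0 °C; pH 7 buffer, MeOH, H2O2, 0 °C
Reagents that add atoms: none
Why: Evans boron syn-aldol reaction in its deconjugative form: soft enolisation gives the Z(O)-dienolate, which adds through its α-carbon to acetaldehyde in a Zimmerman–Traxler chair on the face away from the benzyl group of the R auxiliary, so that C2 (R, vinyl-bearing) and C3 (S, carbinol) of the butanoyl chain are set together as the syn pair.

Step 3
Reactants: 8 (4R)-4-benzyl-3-[(2R,3S)-2-ethenyl-3-hydroxybutanoyl]-1,3-oxazolidin-2-one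
Product: 9 (2S,3S)-2-ethenylbutane-1,3-diol
Conditions: LiBH4, THF, 0 °C to rt
Reagents that add atoms: none
Why: Reductive cleavage of the N-acyl oxazolidinone by borohydride attacks the exocyclic carbonyl only, releases the auxiliary for recovery and should leave the α-stereocentre untouched because no enolisable carbonyl survives; the small water-soluble diol is best carried on after a non-aqueous work-up.

Step 4
Reactants: 9 (2S,3S)-2-ethenylbutane-1,3-diol
Product: 10 (2S,3S)-3-({[tert-butyl(dimethyl)silyl]oxy}methyl)pent-4-en-2-ol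
Conditions: TBSCl (1.05 equiv), imidazole, CH2Cl2, 0 °C
Reagents that add atoms: tert-butyldimethylsilyl chloride, CC(C)(C)[Si](C)(C)Cl
Why: Silyl ether formation with a bulky chlorosilane is strongly selective for the primary over the secondary hydroxyl, which leaves the future C2 oxygen free for the malonate tether.

Step 5
Reactants: 11 hydroxytyrosol
Product: 12 2-[3,4-bis(benzyloxy)phenyl]ethan-1-ol
Conditions: BnBr (2.2 equiv), K2CO3, acetone, reflux, under N2
Reagents that add atoms: benzyl bromide, BrCc1ccccc1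
Why: Williamson ether synthesis in which carbonate ionises only the two phenols, so O-benzylation spares the aliphatic alcohol.

Step 6
Reactants: 12 2-[3,4-bis(benzyloxy)phenyl]ethan-1-ol; 13 acryloyl chloride
Product: 14 2-[3,4-bis(benzyloxy)phenyl]ethyl prop-2-enoate
Conditions: Et3N, CH2Cl2, 0 °C
Reagents that add atoms: none
Why: Acylation of an unhindered primary alcohol by an acid chloride with an amine base is reliable and should not disturb the aryl benzyl ethers.

Step 7
Reactants: 10 (2S,3S)-3-({[tert-butyl(dimethyl)silyl]oxy}methyl)pent-4-en-2-ol; 14 2-[3,4-bis(benzyloxy)phenyl]ethyl prop-2-enoate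
Product: 15 2-[3,4-bis(benzyloxy)phenyl]ethyl (2E,4S,5S)-4-({[tert-butyl(dimethyl)silyl]oxy}methyl)-5-hydroxyhex-2-enoate
Conditions: second-generation Hoveyda–Grubbs catalyst RuCl2(H2IMes)(=CH-C6H4-2-OiPr) (5 mol %), 14 (2 equiv), CH2Cl2, 40 °C
Reagents that add atoms: none
Why: Olefin cross-metathesis between a terminal alkene and an acrylate, a pairing that favours the cross product because the acrylate homodimerises slowly, should give the E-enoate with loss of ethene; the free secondary alcohol and both stereocentres are untouched.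

Step 8
Reactants: 15 2-[3,4-bis(benzyloxy)phenyl]ethyl (2E,4S,5S)-4-({[tert-butyl(dimethyl)silyl]oxy}methyl)-5-hydroxyhex-2-enoate; 16 methyl 3-chloro-3-oxopropanoate (methyl malonyl chloride)
Product: 17 2-[3,4-bis(benzyloxy)phenyl]ethyl (2E,4S,5S)-4-({[tert-butyl(dimethyl)silyl]oxy}methyl)-5-[(3-methoxy-3-oxopropanoyl)oxy]hex-2-enoate
Conditions: pyridine, CH2Cl2, 0 °C
Reagents that add atoms: none
Why: O-acylation of the secondary alcohol by the acid chloride places the C5–C6 unit on the future ring oxygen with retention at the carbinol carbon, pyridine being too weak a base to start the cyclisation.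

Step 9
Reactants: 17 2-[3,4-bis(benzyloxy)phenyl]ethyl (2E,4S,5S)-4-({[tert-butyl(dimethyl)silyl]oxy}methyl)-5-[(3-methoxy-3-oxopropanoyl)oxy]hex-2-enoate
Product: 18 methyl (3R,4R,5S,6S)-4-{2-[2-(3,4-bis(benzyloxy)phenyl)ethoxy]-2-oxoethyl}-5-({[tert-butyl(dimethyl)silyl]oxy}methyl)-6-methyl-2-oxooxane-3-carboxylate (all four substituents equatorial)
Conditions: Cs2CO3 (0.3 equiv), MeCN, 23 to 40 °C; then AcOH, 0 °C
Reagents that add atoms: none
Why: Carbonate removes a proton from the malonate CH2, the only site acidic enough, the stabilised carbanion (future C5) adds to the enoate β-carbon (future C4) and the ester enolate so formed is protonated, the product resting partly as its lactone–ester enolate until the quench. The closest known reaction type is the base-mediated intramolecular Michael addition of an O-tethered malonate to an α,β-unsaturated ester, which gives an α-alkoxycarbonyl δ-lactone. The ring O1–C2–C3–C4–C5–C6 closes in the 6-exo-trig mode. C4 is controlled by the C2 and C3 stereocentres through a chair-like transition state that keeps the C2 methyl, the C3 silyloxymethyl group and the enoate chain equatorial (3,4-trans), while C5 is set by enolisation under the same conditions, which leaves its ester equatorial and trans to the C4 arm. The step needs 3,4-trans diastereoselectivity and conjugate addition in preference to γ-deprotonation or acyl transfer: the trans C2/C3 pattern inherited from the syn-aldol makes the all-equatorial lactone both the kinetic and the thermodynamic product, retro-Michael reopening under the equilibrating conditions should return any cis isomer to it, and the substrate has no free hydroxyl and no other comparably acidic C–H.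

Step 10
Reactants: 18 methyl (3R,4R,5S,6S)-4-{2-[2-(3,4-bis(benzyloxy)phenyl)ethoxy]-2-oxoethyl}-5-({[tert-butyl(dimethyl)silyl]oxy}methyl)-6-methyl-2-oxooxane-3-carboxylate
Product: 20 methyl (2S,3S,4R)-4-{2-[2-(3,4-bis(benzyloxy)phenyl)ethoxy]-2-oxoethyl}-3-({[tert-butyl(dimethyl)silyl]oxy}methyl)-2-methyl-6-{[(trifluoromethyl)sulfonyl]oxy}-3,4-dihydro-2H-pyran-5-carboxylate, via sodium enolate 19 (not isolated)
Conditions: NaH, Et2O, 0 °C; then Tf2O, −78 to 0 °C
Reagents that add atoms: trifluoromethanesulfonic anhydride, O=S(=O)(OS(=O)(=O)C(F)(F)F)C(F)(F)F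
Why: O-sulfonylation of a 1,3-dicarbonyl enolate (enol triflate formation): the only acidic proton is at C5, and the enolate should be trapped on the lactone oxygen, the more enolate-like one because a lactone is held in the less stabilised E-ester geometry, to give the endocyclic ketene acetal triflate; C5 becomes sp2 while C2, C3 and C4 are untouched.

Step 11
Reactants: 20 methyl (2S,3S,4R)-4-{2-[2-(3,4-bis(benzyloxy)phenyl)ethoxy]-2-oxoethyl}-3-({[tert-butyl(dimethyl)silyl]oxy}methyl)-2-methyl-6-{[(trifluoromethyl)sulfonyl]oxy}-3,4-dihydro-2H-pyran-5-carboxylate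
Product: 21 methyl (2S,3S,4R)-4-{2-[2-(3,4-bis(benzyloxy)phenyl)ethoxy]-2-oxoethyl}-3-({[tert-butyl(dimethyl)silyl]oxy}methyl)-2-methyl-3,4-dihydro-2H-pyran-5-carboxylate
Conditions: Pd(OAc)2 (5 mol %), PPh3 (12 mol %), HCO2H, Et3N, DMF, 60 °C
Reagents that add atoms: none
Why: Palladium-catalysed formate reduction of an enol triflate: oxidative addition of the C6–O bond to zerovalent palladium (formed in the flask from Pd(OAc)2 and PPh3), exchange of triflate for formate, loss of CO2 and C–H reductive elimination should replace the triflate by hydrogen and leave the C5=C6 enol ether, the phosphine-ligated homogeneous catalyst sparing the benzyl ethers.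

Step 12
Reactants: 21 methyl (2S,3S,4R)-4-{2-[2-(3,4-bis(benzyloxy)phenyl)ethoxy]-2-oxoethyl}-3-({[tert-butyl(dimethyl)silyl]oxy}methyl)-2-methyl-3,4-dihydro-2H-pyran-5-carboxylate
Product: 22 methyl (2S,3S,4R)-4-{2-[2-(3,4-bis(benzyloxy)phenyl)ethoxy]-2-oxoethyl}-3-(hydroxymethyl)-2-methyl-3,4-dihydro-2H-pyran-5-carboxylate
Conditions: HF·pyridine, pyridine, THF, 0 °C to rt
Reagents that add atoms: none
Why: Fluoride-mediated desilylation of a primary silyl ether under buffered, weakly acidic conditions should free the alcohol without base-catalysed attack on the neighbouring C4 acetate ester; the crude alcohol is oxidised at once.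

Step 13
Reactants: 22 methyl (2S,3S,4R)-4-{2-[2-(3,4-bis(benzyloxy)phenyl)ethoxy]-2-oxoethyl}-3-(hydroxymethyl)-2-methyl-3,4-dihydro-2H-pyran-5-carboxylate
Product: 23 methyl (2S,3R,4R)-4-{2-[2-(3,4-bis(benzyloxy)phenyl)ethoxy]-2-oxoethyl}-3-formyl-2-methyl-3,4-dihydro-2H-pyran-5-carboxylate
Conditions: Dess–Martin periodinane, CH2Cl2, 0 °C to rt
Reagents that add atoms: none
Why: Dess–Martin oxidation turns the primary alcohol into the aldehyde under non-basic conditions, and C3, now α to the formyl group, should hold its configuration because the trans,trans arrangement is also the more stable one.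

Step 14
Reactants: 23 methyl (2S,3R,4R)-4-{2-[2-(3,4-bis(benzyloxy)phenyl)ethoxy]-2-oxoethyl}-3-formyl-2-methyl-3,4-dihydro-2H-pyran-5-carboxylate
Product: 24 methyl (2S,3R,4R)-4-{2-[2-(3,4-dihydroxyphenyl)ethoxy]-2-oxoethyl}-3-formyl-2-methyl-3,4-dihydro-2H-pyran-5-carboxylate
Conditions: H2 (1 atm), Pd/C, EtOAc, rt
Reagents that add atoms: none
Why: Hydrogenolysis of the two aryl benzyl ethers is fast under these neutral conditions, under which an aliphatic aldehyde, the homobenzylic ester and the ester-conjugated enol ether are expected to be inert, so the catechol is released without acid or base.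

Compound list

1 | (R)-4-benzyl-1,3-oxazolidin-2-one | O=C1N[C@H](Cc2ccccc2)CO1 | starting material
2 | (E)-but-2-enoyl chloride (crotonyl chloride) | C/C=C/C(Cl)=O | starting material
3 | lithium salt of (R)-4-benzyl-1,3-oxazolidin-2-one (N-lithio oxazolidinone) | O=C1[N-][C@H](Cc2ccccc2)CO1.[Li+] | intermediate
4 | (4R)-4-benzyl-3-[(2E)-but-2-enoyl]-1,3-oxazolidin-2-one | C/C=C/C(=O)N1[C@H](Cc2ccccc2)COC1=O | intermediate
5 | acetaldehyde | CC=O | starting material
6 | (4R)-4-benzyl-3-{(1Z)-1-[(dibutylboranyl)oxy]buta-1,3-dien-1-yl}-1,3-oxazolidin-2-one (Z-boron dienolate) | C=C/C=C(\OB(CCCC)CCCC)N1[C@H](Cc2ccccc2)COC1=O | intermediate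
7 | O-dibutylboranyl derivative of aldol 8 (boron aldolate) | CCCCB(CCCC)O[C@@H](C)[C@H](C(=O)N1[C@H](Cc2ccccc2)COC1=O)C=C | intermediate
8 | (4R)-4-benzyl-3-[(2R,3S)-2-ethenyl-3-hydroxybutanoyl]-1,3-oxazolidin-2-one | O[C@@H](C)[C@H](C(=O)N1[C@H](Cc2ccccc2)COC1=O)C=C | intermediate
9 | (2S,3S)-2-ethenylbutane-1,3-diol | O[C@@H](C)[C@H](CO)C=C | intermediate
10 | (2S,3S)-3-({[tert-butyl(dimethyl)silyl]oxy}methyl)pent-4-en-2-ol | O[C@@H](C)[C@H](CO[Si](C)(C)C(C)(C)C)C=C | intermediate
11 | hydroxytyrosol, 4-(2-hydroxyethyl)benzene-1,2-diol | OCCc1ccc(O)c(O)c1 | starting material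
12 | 2-[3,4-bis(benzyloxy)phenyl]ethan-1-ol | OCCc1ccc(OCc2ccccc2)c(OCc2ccccc2)c1 | intermediate
13 | acryloyl chloride | C=CC(Cl)=O | starting material
14 | 2-[3,4-bis(benzyloxy)phenyl]ethyl prop-2-enoate | C=CC(=O)OCCc1ccc(OCc2ccccc2)c(OCc2ccccc2)c1 | intermediate
15 | 2-[3,4-bis(benzyloxy)phenyl]ethyl (2E,4S,5S)-4-({[tert-butyl(dimethyl)silyl]oxy}methyl)-5-hydroxyhex-2-enoate | O[C@@H](C)[C@H](CO[Si](C)(C)C(C)(C)C)/C=C/C(=O)OCCc1ccc(OCc2ccccc2)c(OCc2ccccc2)c1 | intermediate
16 | methyl 3-chloro-3-oxopropanoate (methyl malonyl chloride) | COC(=O)CC(Cl)=O | starting material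
17 | 2-[3,4-bis(benzyloxy)phenyl]ethyl (2E,4S,5S)-4-({[tert-butyl(dimethyl)silyl]oxy}methyl)-5-[(3-methoxy-3-oxopropanoyl)oxy]hex-2-enoate | COC(=O)CC(=O)O[C@@H](C)[C@H](CO[Si](C)(C)C(C)(C)C)/C=C/C(=O)OCCc1ccc(OCc2ccccc2)c(OCc2ccccc2)c1 | intermediate
18 | methyl (3R,4R,5S,6S)-4-{2-[2-(3,4-bis(benzyloxy)phenyl)ethoxy]-2-oxoethyl}-5-({[tert-butyl(dimethyl)silyl]oxy}methyl)-6-methyl-2-oxooxane-3-carboxylate | COC(=O)[C@@H]1C(=O)O[C@@H](C)[C@H](CO[Si](C)(C)C(C)(C)C)[C@H]1CC(=O)OCCc1ccc(OCc2ccccc2)c(OCc2ccccc2)c1 | intermediate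
19 | sodium enolate of lactone 18 | COC(=O)C1=C([O-])O[C@@H](C)[C@H](CO[Si](C)(C)C(C)(C)C)[C@H]1CC(=O)OCCc1ccc(OCc2ccccc2)c(OCc2ccccc2)c1.[Na+] | intermediate
20 | methyl (2S,3S,4R)-4-{2-[2-(3,4-bis(benzyloxy)phenyl)ethoxy]-2-oxoethyl}-3-({[tert-butyl(dimethyl)silyl]oxy}methyl)-2-methyl-6-{[(trifluoromethyl)sulfonyl]oxy}-3,4-dihydro-2H-pyran-5-carboxylate | COC(=O)C1=C(OS(=O)(=O)C(F)(F)F)O[C@@H](C)[C@H](CO[Si](C)(C)C(C)(C)C)[C@H]1CC(=O)OCCc1ccc(OCc2ccccc2)c(OCc2ccccc2)c1 | intermediate
21 | methyl (2S,3S,4R)-4-{2-[2-(3,4-bis(benzyloxy)phenyl)ethoxy]-2-oxoethyl}-3-({[tert-butyl(dimethyl)silyl]oxy}methyl)-2-methyl-3,4-dihydro-2H-pyran-5-carboxylate | COC(=O)C1=CO[C@@H](C)[C@H](CO[Si](C)(C)C(C)(C)C)[C@H]1CC(=O)OCCc1ccc(OCc2ccccc2)c(OCc2ccccc2)c1 | intermediate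
22 | methyl (2S,3S,4R)-4-{2-[2-(3,4-bis(benzyloxy)phenyl)ethoxy]-2-oxoethyl}-3-(hydroxymethyl)-2-methyl-3,4-dihydro-2H-pyran-5-carboxylate | COC(=O)C1=CO[C@@H](C)[C@H](CO)[C@H]1CC(=O)OCCc1ccc(OCc2ccccc2)c(OCc2ccccc2)c1 | intermediate
23 | methyl (2S,3R,4R)-4-{2-[2-(3,4-bis(benzyloxy)phenyl)ethoxy]-2-oxoethyl}-3-formyl-2-methyl-3,4-dihydro-2H-pyran-5-carboxylate | COC(=O)C1=CO[C@@H](C)[C@H](C=O)[C@H]1CC(=O)OCCc1ccc(OCc2ccccc2)c(OCc2ccccc2)c1 | intermediate
24 | methyl (2S,3R,4R)-4-{2-[2-(3,4-dihydroxyphenyl)ethoxy]-2-oxoethyl}-3-formyl-2-methyl-3,4-dihydro-2H-pyran-5-carboxylate | COC(=O)C1=CO[C@@H](C)[C@H](C=O)[C@H]1CC(=O)OCCc1ccc(O)c(O)c1 | target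

Total step count: 14. Longest linear sequence: 12 steps (steps 1–4 and 7–14, from compound 1); the side arm (steps 5 and 6) joins at step 7.

Steps most likely to fail

Step 9. The closure may fail to drain fully to the 3,4-trans lactone, or the base may instead remove the γ-proton of the enoate and expel the malonate as a dienoate. The fallback changes from a basic, equilibrating closure to a Lewis-acid, kinetically controlled one. Malonate 17 would be treated with TMSOTf and Et3N in CH2Cl2 at 0 °C to give its trimethylsilyl ketene acetal F1. F1 would then be closed with TiCl4 in CH2Cl2 at −78 °C in an intramolecular Mukaiyama–Michael addition through the same all-equatorial chair. Aqueous work-up should return lactone 18.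

Step 10. Sulfonylation may take place at the methyl ester oxygen or at carbon instead of the lactone oxygen, or the ketene acetal triflate may decompose before it is reduced. The fallback removes the choice between two enolate oxygens by a lactone-to-alkoxyacrylate transposition. From lactone 18, Krapcho demethoxycarbonylation (LiCl, wet DMSO, 130 °C) would give the unsubstituted δ-lactone F2. Claisen formylation at the lactone α-carbon (NaH, HCO2Me, THF, 0 °C to rt) would give the hydroxymethylene lactone F3. Brief treatment of F3 with methanolic HCl (from AcCl in MeOH, 0 °C) should open the lactone to the methyl ester, close the freed C2 hydroxyl onto the formyl carbon and dehydrate. The old lactone carbonyl thus becomes the C5 ester and the formyl carbon becomes C6. The primary silyl ether is expected to be lost in the same operation, so the sequence would rejoin the route at alcohol 22, which is oxidised at once.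

Step 7. The branched allylic position of alkene 10 may engage the ruthenium carbene too slowly, so that acrylate homodimerisation and alkene isomerisation take over. The fallback replaces metathesis by oxidative cleavage and olefination. From alkene 10, ozonolysis (O3, CH2Cl2, −78 °C; then PPh3) would give the β-hydroxy aldehyde F4, used cold and crude. Alcohol 12 would be heated with (triphenylphosphoranylidene)ketene, Ph3P=C=C=O, in toluene to give the stabilised ester ylide F5. Base-free, E-selective Wittig olefination of F4 with F5 (CH2Cl2, rt) should return enoate 15.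

Further compounds

F1 | step 9 | 2-[3,4-bis(benzyloxy)phenyl]ethyl (2E,4S,5S)-4-({[tert-butyl(dimethyl)silyl]oxy}methyl)-5-({3-methoxy-3-[(trimethylsilyl)oxy]prop-2-enoyl}oxy)hex-2-enoate | COC(O[Si](C)(C)C)=CC(=O)O[C@@H](C)[C@H](CO[Si](C)(C)C(C)(C)C)/C=C/C(=O)OCCc1ccc(OCc2ccccc2)c(OCc2ccccc2)c1
F2 | step 10 | 2-[3,4-bis(benzyloxy)phenyl]ethyl [(2S,3S,4S)-3-({[tert-butyl(dimethyl)silyl]oxy}methyl)-2-methyl-6-oxooxan-4-yl]acetate (ring stereocentres as in 18) | C1C(=O)O[C@@H](C)[C@H](CO[Si](C)(C)C(C)(C)C)[C@H]1CC(=O)OCCc1ccc(OCc2ccccc2)c(OCc2ccccc2)c1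
F3 | step 10 | 2-[3,4-bis(benzyloxy)phenyl]ethyl [(2S,3S,4R)-3-({[tert-butyl(dimethyl)silyl]oxy}methyl)-5-(hydroxymethylidene)-2-methyl-6-oxooxan-4-yl]acetate | OC=C1C(=O)O[C@@H](C)[C@H](CO[Si](C)(C)C(C)(C)C)[C@H]1CC(=O)OCCc1ccc(OCc2ccccc2)c(OCc2ccccc2)c1
F4 | step 7 | (2S,3S)-2-({[tert-butyl(dimethyl)silyl]oxy}methyl)-3-hydroxybutanal | O[C@@H](C)[C@H](CO[Si](C)(C)C(C)(C)C)C=O
F5 | step 7 | 2-[3,4-bis(benzyloxy)phenyl]ethyl (triphenyl-λ5-phosphanylidene)acetate | O=C(C=P(c1ccccc1)(c1ccccc1)c1ccccc1)OCCc1ccc(OCc2ccccc2)c(OCc2ccccc2)c1
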